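The route rests on cutting the C1–C10 bond of the 3(2H)-furanone (germacrane numbering). C10 carries a methyl group, the ring oxygen and C9: it is a lactic acid α-carbon, while C3 is at the ketone level and shares that oxygen. (R)-Lactic acid is therefore condensed with a β-keto Weinreb amide to a 1,3-dioxolan-4-one whose acetal carbon is C3. Its enolate is acylated by the amide arm: one operation closes the five-membered O–C3–C2–C1–C10 ring and sets the quaternary C10 by self-regeneration of the lactate stereocentre. Thiolysis and dehydration then unveil the furanone; a CrCl2-mediated Barbier macrocyclisation builds the ten-membered ring and lactone.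

Key step: step 7

Remark (assumption): atoms are numbered as in germacranolides (C1 ketone, C2=C3, ring oxygen between C3 and C10, C4 methyl-bearing, C5 and C9 carbinols, C6 lactone carbinol, C7, C8 ester carbinol, C11–C13 methylene lactone unit); the acetal isomer drawn for 13 is assumed to be the thermodynamically preferred one; TBS = tert-butyldimethylsilyl, MOM = methoxymethyl.

Step 1
Reactants: 1 (R)-but-3-yn-2-ol
Product: 2 (R)-but-3-yn-2-yl methanesulfonate
Conditions: MsCl, Et3N, CH2Cl2, 0 °C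
Reagents that add atoms: methanesulfonyl chloride, CS(=O)(=O)Cl
Why: O-Sulfonylation of the secondary propargylic alcohol touches only the O–H bond, so the stereocentre is carried over unchanged.

Step 2
Reactants: 2 (R)-but-3-yn-2-yl methanesulfonate; 3 (tert-butyldimethylsilyloxy)acetaldehyde
Product: 5 (2S,3S)-1-(tert-butyldimethylsilyloxy)-3-methylpent-4-yn-2-ol, via allenylindium 4 (not isolated)
Conditions: Pd(OAc)2 (cat.), PPh3 (cat.), InI, THF–HMPA, rt
Reagents that add atoms: none
Why: Marshall propargylation: zerovalent palladium opens the mesylate anti (SN2') and transmetalation gives allenylindium 4, whose cyclic SE2' addition to 3 should give the anti homopropargylic alcohol, C4 following from the mesylate with net inversion and C5 from the chair-like transition state.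

Step 3
Reactants: 5 (2S,3S)-1-(tert-butyldimethylsilyloxy)-3-methylpent-4-yn-2-ol
Product: 6 (2S,3S)-1,2-bis(tert-butyldimethylsilyloxy)-3-methylpent-4-yne
Conditions: TBSOTf, 2,6-lutidine, CH2Cl2, −78 °C
Reagents that add atoms: tert-butyldimethylsilyl triflate, CC(C)(C)[Si](C)(C)OS(=O)(=O)C(F)(F)F
Why: Standard silylation of the secondary alcohol with the silyl triflate and a hindered base; no stereocentre is touched.

Step 4
Reactants: 6 (2S,3S)-1,2-bis(tert-butyldimethylsilyloxy)-3-methylpent-4-yne; 7 N-methoxy-N-methylcarbamoyl chloride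
Product: 9 (4S,5S)-5,6-bis(tert-butyldimethylsilyloxy)-N-methoxy-N,4-dimethylhex-2-ynamide, via lithium acetylide 8 (not isolated)
Conditions: n-BuLi, THF, −78 °C; then 7, −78 to 0 °C
Reagents that add atoms: none
Why: Acylation of the lithium acetylide with the carbamoyl chloride gives the alkynyl Weinreb amide and brings in C1 at the acid oxidation level.

Step 5
Reactants: 9 (4S,5S)-5,6-bis(tert-butyldimethylsilyloxy)-N-methoxy-N,4-dimethylhex-2-ynamide
Product: 10 (4R,5S)-5,6-bis(tert-butyldimethylsilyloxy)-N-methoxy-N,4-dimethyl-3-oxohexanamide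
Conditions: Ph3PAuCl (cat.), AgOTf (cat.), H2O, 1,4-dioxane, rt
Reagents that add atoms: water, O
Why: Ph3PAuCl/AgOTf-catalysed conjugate hydration of the ynamide delivers water to C3 (β to the amide) and gives the β-keto amide under near-neutral conditions, so the now enolisable C4 centre should survive.

Step 6
Reactants: 10 (4R,5S)-5,6-bis(tert-butyldimethylsilyloxy)-N-methoxy-N,4-dimethyl-3-oxohexanamide; 11 (R)-lactic acid
Product: 13 2-[(2R,5R)-2-[(2R,3S)-3,4-bis(tert-butyldimethylsilyloxy)butan-2-yl]-5-methyl-4-oxo-1,3-dioxolan-2-yl]-N-methoxy-N-methylacetamide, via bis-silyl lactate 12 (not isolated)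
Conditions: 11, BSA, CH2Cl2, rt; then 10, TMSOTf (cat.), −78 to −20 °C
Reagents that add atoms: none
Why: Noyori-type acetalisation (TMSOTf-catalysed condensation of a bis-silylated α-hydroxy acid with a ketone) forms the 1,3-dioxolan-4-one; the new acetal centre C3 is set relative to the lactate centre under equilibrating conditions, the bulky C4 branch taking the face of the C10 methyl so that the amide arm lies cis to C10–H, and the minor isomer is removed by chromatography.

Step 7
Reactants: 13 2-[(2R,5R)-2-[(2R,3S)-3,4-bis(tert-butyldimethylsilyloxy)butan-2-yl]-5-methyl-4-oxo-1,3-dioxolan-2-yl]-N-methoxy-N-methylacetamide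
Product: 16 (1R,4S)-1-[(2R,3S)-3,4-bis(tert-butyldimethylsilyloxy)butan-2-yl]-4-methyl-2,7-dioxabicyclo[2.2.1]heptane-3,5-dione, via lithium enolate 14 (not isolated), via tetrahedral adduct 15 (not isolated)
Conditions: LiN(SiMe3)2, THF, −78 to −40 °C; AcOH, −78 °C
Reagents that add atoms: none
Why: Proposed new method: LiN(SiMe3)2 removes the C10 proton of the dioxolanone (an α-alkoxy lactone C–H, several pK units more acidic than the amide CH2, so the acetal is not lost by β-elimination), and the planar enolate carbon attacks the Weinreb amide carbonyl C1 of the arm held on the acetal carbon C3, the lithium-chelated tetrahedral adduct 15 surviving until the acid quench. The closest known reactions are the diastereoselective alkylations and acylations of 1,3-dioxolan-4-one enolates that regenerate the lactate stereocentre, and intramolecular Claisen acylations of ester enolates by Weinreb amides; the bridged version is not known. One ring is closed, the oxolan-3-one ring O–C3–C2–C1–C10, by a 5-exo-trig attack that turns the dioxolanone into a 2,7-dioxabicyclo[2.2.1]heptane. The only new stereocentre, C10, is controlled by the acetal stereocentre C3: the two-carbon arm can reach the enolate only from its own face, which is the face of the former C10–H, so C1 replaces that hydrogen with retention and (R)-lactic acid gives (10S). The step needs C-acylation at low temperature before the enolate decays, which the five-membered closure onto a chelating amide should secure, and it needs C4 and C5 to stay untouched, which holds because C4–H now lies next to an acetal carbon and is not acidic.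

Step 8
Reactants: 16 (1R,4S)-1-[(2R,3S)-3,4-bis(tert-butyldimethylsilyloxy)butan-2-yl]-4-methyl-2,7-dioxabicyclo[2.2.1]heptane-3,5-dione
Product: 18 S-ethyl (2S)-5-[(2R,3S)-3,4-bis(tert-butyldimethylsilyloxy)butan-2-yl]-2-methyl-3-oxo-2,3-dihydrofuran-2-carbothioate, via hemiketal thioester 17 (not isolated)
Conditions: EtSH, Et3N, CH2Cl2, 0 °C; then TsOH·H2O (cat.), rt
Reagents that add atoms: ethanethiol, CCS
Why: Thiolate attacks the strained acylal carbonyl C9 (acyl–oxygen cleavage) to give the thioester and the C3 hemiketal 17, which loses water under acid as in the classical last step of 3(2H)-furanone syntheses; C10 is untouched.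

Step 9
Reactants: 18 S-ethyl (2S)-5-[(2R,3S)-3,4-bis(tert-butyldimethylsilyloxy)butan-2-yl]-2-methyl-3-oxo-2,3-dihydrofuran-2-carbothioate
Product: 19 (2R)-5-[(2R,3S)-3,4-bis(tert-butyldimethylsilyloxy)butan-2-yl]-2-methyl-3-oxo-2,3-dihydrofuran-2-carbaldehyde
Conditions: Et3SiH, Pd/C, acetone, rt
Reagents that add atoms: none
Why: Fukuyama reduction: Pd/C-catalysed hydrosilane reduction of the thioester stops at the aldehyde and leaves the vinylogous ester carbonyl and the silyl ethers alone.

Step 10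
Reactants: 19 (2R)-5-[(2R,3S)-3,4-bis(tert-butyldimethylsilyloxy)butan-2-yl]-2-methyl-3-oxo-2,3-dihydrofuran-2-carbaldehyde; 20 allyl methoxymethyl ether
Product: 22 (2R)-5-[(2R,3S)-3,4-bis(tert-butyldimethylsilyloxy)butan-2-yl]-2-[(1R,2S)-1-hydroxy-2-(methoxymethoxy)but-3-en-1-yl]-2-methylfuran-3(2H)-one, via allylborane 21 (not isolated)
Conditions: 20, s-BuLi, THF, −78 °C; (+)-Ipc2BOMe; BF3·OEt2; then 19, −78 °C; H2O2, pH 7 buffer
Reagents that add atoms: none
Why: Brown alkoxyallylboration: the (Z)-γ-alkoxyallylborane 21 adds through a chair transition state, which gives the syn C8/C9 relationship, and the Ipc groups derived from (−)-α-pinene direct it to the re face of the aldehyde, so that C9 (R) and C8 (S) are set by the reagent.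

Step 11
Reactants: 22 (2R)-5-[(2R,3S)-3,4-bis(tert-butyldimethylsilyloxy)butan-2-yl]-2-[(1R,2S)-1-hydroxy-2-(methoxymethoxy)but-3-en-1-yl]-2-methylfuran-3(2H)-one
Product: 23 (2R)-5-[(2R,3S)-3,4-bis(tert-butyldimethylsilyloxy)butan-2-yl]-2-[(1R,2S)-1-(tert-butyldimethylsilyloxy)-2-(methoxymethoxy)but-3-en-1-yl]-2-methylfuran-3(2H)-one
Conditions: TBSOTf, 2,6-lutidine, CH2Cl2, −40 °C
Reagents that add atoms: tert-butyldimethylsilyl triflate, CC(C)(C)[Si](C)(C)OS(=O)(=O)C(F)(F)F
Why: Silylation of the hindered C9 alcohol with the silyl triflate; no stereocentre is touched.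

Step 12
Reactants: 23 (2R)-5-[(2R,3S)-3,4-bis(tert-butyldimethylsilyloxy)butan-2-yl]-2-[(1R,2S)-1-(tert-butyldimethylsilyloxy)-2-(methoxymethoxy)but-3-en-1-yl]-2-methylfuran-3(2H)-one
Product: 24 (2R,3R)-3-(tert-butyldimethylsilyloxy)-3-[(2R)-5-[(2R,3S)-3,4-bis(tert-butyldimethylsilyloxy)butan-2-yl]-2-methyl-3-oxo-2,3-dihydrofuran-2-yl]-2-(methoxymethoxy)propanal
Conditions: OsO4 (cat.), NaIO4, 2,6-lutidine, dioxane–H2O, rt
Reagents that add atoms: sodium periodate, [Na+].[O-]I(=O)(=O)=O
Why: Lemieux–Johnson cleavage (OsO4-catalysed dihydroxylation, then NaIO4) of the monosubstituted alkene, which is far more reactive toward OsO4 than the push–pull C2=C3 bond of the furanone.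

Step 13
Reactants: 24 (2R,3R)-3-(tert-butyldimethylsilyloxy)-3-[(2R)-5-[(2R,3S)-3,4-bis(tert-butyldimethylsilyloxy)butan-2-yl]-2-methyl-3-oxo-2,3-dihydrofuran-2-yl]-2-(methoxymethoxy)propanal; 25 methyl acrylate
Product: 26 Morita–Baylis–Hillman adduct: methyl 2-methylidene-3-hydroxy ester formed at the aldehyde carbon of 24 (C7 carbinol as both epimers; all other centres as in 24)
Conditions: 25, DABCO, MeOH, rt
Reagents that add atoms: none
Why: Morita–Baylis–Hillman reaction of the α-alkoxy aldehyde with methyl acrylate; the new C7 carbinol centre is formed without control, which does not matter because it is removed in step 14.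

Step 14
Reactants: 26 Morita–Baylis–Hillman adduct
Product: 27 methyl (Z)-2-(bromomethyl)enoate: C7=C11 alkene with C8 (OMOM) cis to CH2Br; C9, C5 and C6 oxygens as TBS ethers; centres as in 24
Conditions: NBS, Me2S, CH2Cl2, 0 °C
Reagents that add atoms: N-bromosuccinimide, O=C1CCC(=O)N1Br
Why: Corey–Kim-type bromination (NBS/Me2S) of the allylic alcohol with SN2' transposition gives the thermodynamically preferred (Z)-2-(bromomethyl)enoate.

Step 15
Reactants: 27 methyl (Z)-2-(bromomethyl)enoate
Product: 28 C6 primary alcohol of 27 (primary TBS ether removed; C5 and C9 TBS ethers and C8 MOM ether kept)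
Conditions: CSA (cat.), MeOH–CH2Cl2, 0 °C
Reagents that add atoms: none
Why: Acid-catalysed methanolysis removes the primary silyl ether much faster than the two secondary ones; MOM ether and allylic bromide should survive at 0 °C.

Step 16
Reactants: 28 C6 primary alcohol
Product: 29 C6 aldehyde (α-silyloxy aldehyde carrying the allylic bromide arm)
Conditions: Dess–Martin periodinane, NaHCO3, CH2Cl2, rt
Reagents that add atoms: none
Why: Dess–Martin oxidation of the primary alcohol gives the α-silyloxy aldehyde without epimerising C5.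

Step 17
Reactants: 29 C6 aldehyde
Product: 32 macrolactone: 5,9-bis(TBS) ether and 8-MOM ether of the 8-deacyl target (all seven stereocentres as in the target), via allylchromium 30 (not isolated), via hydroxy ester 31 (not isolated)
Conditions: CrCl2, THF–DMF (high dilution), rt
Reagents that add atoms: none
Why: Intramolecular Barbier-type (Nozaki–Hiyama) allylation: CrCl2 converts the allylic bromide into allylchromium 30, which adds through C7 to the C6 aldehyde in a cyclic transition state held by the furanone-bridged chain, expected to give the trans C6/C7 relationship of the ring-fused lactone (both centres set by macrocyclic control), and the hydroxy ester 31 lactonises.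

Step 18
Reactants: 32 macrolactone (8-MOM ether)
Product: 33 5,9-bis(TBS) ether of the 8-deacyl target (C8–OH free)
Conditions: Me2BBr, CH2Cl2, −78 °C; aq. NaHCO3
Reagents that add atoms: none
Why: Me2BBr cleaves the MOM acetal at low temperature and should leave the silyl ethers and the α-methylene lactone untouched.

Step 19
Reactants: 33 5,9-bis(TBS) ether of the 8-deacyl target; 34 3-methylbutanoic (isovaleric) anhydride
Product: 35 5,9-bis(TBS) ether of the target
Conditions: 34, Et3N, DMAP (cat.), CH2Cl2, 0 °C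
Reagents that add atoms: none
Why: DMAP-catalysed acylation of the only free hydroxyl group (C8) with the anhydride.

Step 20
Reactants: 35 5,9-bis(TBS) ether of the target
Product: 36 (4R,5S,6S,7S,8S,9R,10R)-5,9-dihydroxy-8-(3-methylbutanoyloxy)-1-oxo-3,10-epoxygermacra-2,11(13)-dien-12,6-olide (target)
Conditions: HF·pyridine, THF, 0 °C to rt
Reagents that add atoms: none
Why: Fluoride-mediated removal of both silyl ethers under mildly acidic conditions, which should not cause acyl migration from O8 to O9 or addition to the α-methylene lactone.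

Compound list
1 | (R)-but-3-yn-2-ol | O[C@H](C)C#C | starting material
2 | (R)-but-3-yn-2-yl methanesulfonate | CS(=O)(=O)O[C@H](C)C#C | intermediate
3 | (tert-butyldimethylsilyloxy)acetaldehyde | CC(C)(C)[Si](C)(C)OCC=O | starting material
4 | buta-1,2-dienylindium iodide methanesulfonate (axially chiral; indium anti to the departed mesylate) | [H]C(C)=[C@]=C([H])[In](I)OS(C)(=O)=O | intermediate
5 | (2S,3S)-1-(tert-butyldimethylsilyloxy)-3-methylpent-4-yn-2-ol | CC(C)(C)[Si](C)(C)OC[C@@H](O)[C@@H](C)C#C | intermediate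
6 | (2S,3S)-1,2-bis(tert-butyldimethylsilyloxy)-3-methylpent-4-yne | CC(C)(C)[Si](C)(C)OC[C@@H](O[Si](C)(C)C(C)(C)C)[C@@H](C)C#C | intermediate
7 | N-methoxy-N-methylcarbamoyl chloride | CON(C)C(Cl)=O | starting material
8 | lithium acetylide of 6 | CC(C)(C)[Si](C)(C)OC[C@@H](O[Si](C)(C)C(C)(C)C)[C@@H](C)C#C[Li] | intermediate
9 | (4S,5S)-5,6-bis(tert-butyldimethylsilyloxy)-N-methoxy-N,4-dimethylhex-2-ynamide | CC(C)(C)[Si](C)(C)OC[C@@H](O[Si](C)(C)C(C)(C)C)[C@@H](C)C#CC(=O)N(C)OC | intermediate
10 | (4R,5S)-5,6-bis(tert-butyldimethylsilyloxy)-N-methoxy-N,4-dimethyl-3-oxohexanamide | CC(C)(C)[Si](C)(C)OC[C@@H](O[Si](C)(C)C(C)(C)C)[C@@H](C)C(=O)CC(=O)N(C)OC | intermediate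
11 | (R)-lactic acid | C[C@@H](O)C(=O)O | starting material
12 | trimethylsilyl (R)-2-(trimethylsilyloxy)propanoate | C[C@@H](O[Si](C)(C)C)C(=O)O[Si](C)(C)C | intermediate
13 | 2-[(2R,5R)-2-[(2R,3S)-3,4-bis(tert-butyldimethylsilyloxy)butan-2-yl]-5-methyl-4-oxo-1,3-dioxolan-2-yl]-N-methoxy-N-methylacetamide | CC(C)(C)[Si](C)(C)OC[C@@H](O[Si](C)(C)C(C)(C)C)[C@@H](C)[C@@]1(CC(=O)N(C)OC)OC(=O)[C@@H](C)O1 | intermediate
14 | lithium enolate of 13 (C10 deprotonated) | CC(C)(C)[Si](C)(C)OC[C@@H](O[Si](C)(C)C(C)(C)C)[C@@H](C)[C@@]1(CC(=O)N(C)OC)OC(O[Li])=C(C)O1 | intermediate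
15 | lithium alkoxide of the bicyclic N,O-hemiaminal (tetrahedral adduct at C1) | CC(C)(C)[Si](C)(C)OC[C@@H](O[Si](C)(C)C(C)(C)C)[C@@H](C)[C@]12CC(O[Li])(N(C)OC)[C@](C)(O1)C(=O)O2 | intermediate
16 | (1R,4S)-1-[(2R,3S)-3,4-bis(tert-butyldimethylsilyloxy)butan-2-yl]-4-methyl-2,7-dioxabicyclo[2.2.1]heptane-3,5-dione | CC(C)(C)[Si](C)(C)OC[C@@H](O[Si](C)(C)C(C)(C)C)[C@@H](C)[C@]12CC(=O)[C@](C)(O1)C(=O)O2 | intermediate
17 | S-ethyl (2S,5S)-5-[(2R,3S)-3,4-bis(tert-butyldimethylsilyloxy)butan-2-yl]-5-hydroxy-2-methyl-3-oxooxolane-2-carbothioate | CC(C)(C)[Si](C)(C)OC[C@@H](O[Si](C)(C)C(C)(C)C)[C@@H](C)[C@]1(O)CC(=O)[C@](C)(O1)C(=O)SCC | intermediate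
18 | S-ethyl (2S)-5-[(2R,3S)-3,4-bis(tert-butyldimethylsilyloxy)butan-2-yl]-2-methyl-3-oxo-2,3-dihydrofuran-2-carbothioate | CC(C)(C)[Si](C)(C)OC[C@@H](O[Si](C)(C)C(C)(C)C)[C@@H](C)C1=CC(=O)[C@](C)(O1)C(=O)SCC | intermediate
19 | (2R)-5-[(2R,3S)-3,4-bis(tert-butyldimethylsilyloxy)butan-2-yl]-2-methyl-3-oxo-2,3-dihydrofuran-2-carbaldehyde | CC(C)(C)[Si](C)(C)OC[C@@H](O[Si](C)(C)C(C)(C)C)[C@@H](C)C1=CC(=O)[C@](C)(O1)C=O | intermediate
20 | allyl methoxymethyl ether (3-(methoxymethoxy)prop-1-ene) | C=CCOCOC | starting material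
21 | [(Z)-3-(methoxymethoxy)allyl]diisopinocampheylborane (Ipc from (−)-α-pinene) | COCO/C=C\CB([C@H]1C[C@H]2C[C@@H]([C@@H]1C)C2(C)C)[C@H]1C[C@H]2C[C@@H]([C@@H]1C)C2(C)C | intermediate
22 | (2R)-5-[(2R,3S)-3,4-bis(tert-butyldimethylsilyloxy)butan-2-yl]-2-[(1R,2S)-1-hydroxy-2-(methoxymethoxy)but-3-en-1-yl]-2-methylfuran-3(2H)-one | CC(C)(C)[Si](C)(C)OC[C@@H](O[Si](C)(C)C(C)(C)C)[C@@H](C)C1=CC(=O)[C@](C)(O1)[C@H](O)[C@@H](OCOC)C=C | intermediate
23 | (2R)-5-[(2R,3S)-3,4-bis(tert-butyldimethylsilyloxy)butan-2-yl]-2-[(1R,2S)-1-(tert-butyldimethylsilyloxy)-2-(methoxymethoxy)but-3-en-1-yl]-2-methylfuran-3(2H)-one | CC(C)(C)[Si](C)(C)OC[C@@H](O[Si](C)(C)C(C)(C)C)[C@@H](C)C1=CC(=O)[C@](C)(O1)[C@H](O[Si](C)(C)C(C)(C)C)[C@@H](OCOC)C=C | intermediate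
24 | (2R,3R)-3-(tert-butyldimethylsilyloxy)-3-[(2R)-5-[(2R,3S)-3,4-bis(tert-butyldimethylsilyloxy)butan-2-yl]-2-methyl-3-oxo-2,3-dihydrofuran-2-yl]-2-(methoxymethoxy)propanal | CC(C)(C)[Si](C)(C)OC[C@@H](O[Si](C)(C)C(C)(C)C)[C@@H](C)C1=CC(=O)[C@](C)(O1)[C@H](O[Si](C)(C)C(C)(C)C)[C@@H](OCOC)C=O | intermediate
25 | methyl acrylate | C=CC(=O)OC | starting material
26 | Morita–Baylis–Hillman adduct of 24 (C7 carbinol epimers; other centres as in 24) | CC(C)(C)[Si](C)(C)OC[C@@H](O[Si](C)(C)C(C)(C)C)[C@@H](C)C1=CC(=O)[C@](C)(O1)[C@H](O[Si](C)(C)C(C)(C)C)[C@@H](OCOC)C(O)C(=C)C(=O)OC | intermediate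
27 | methyl (Z)-2-(bromomethyl)enoate (C7=C11; centres as in 24) | CC(C)(C)[Si](C)(C)OC[C@@H](O[Si](C)(C)C(C)(C)C)[C@@H](C)C1=CC(=O)[C@](C)(O1)[C@H](O[Si](C)(C)C(C)(C)C)[C@@H](OCOC)/C=C(\CBr)C(=O)OC | intermediate
28 | C6 primary alcohol of 27 | OC[C@@H](O[Si](C)(C)C(C)(C)C)[C@@H](C)C1=CC(=O)[C@](C)(O1)[C@H](O[Si](C)(C)C(C)(C)C)[C@@H](OCOC)/C=C(\CBr)C(=O)OC | intermediate
29 | C6 aldehyde with the allylic bromide arm | O=C[C@@H](O[Si](C)(C)C(C)(C)C)[C@@H](C)C1=CC(=O)[C@](C)(O1)[C@H](O[Si](C)(C)C(C)(C)C)[C@@H](OCOC)/C=C(\CBr)C(=O)OC | intermediate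
30 | allylchromium dichloride derived from 29 | O=C[C@@H](O[Si](C)(C)C(C)(C)C)[C@@H](C)C1=CC(=O)[C@](C)(O1)[C@H](O[Si](C)(C)C(C)(C)C)[C@@H](OCOC)/C=C(\C[Cr](Cl)Cl)C(=O)OC | intermediate
31 | macrocyclic hydroxy ester (ten-membered ring closed C6–C7; C6–OH free; C7 bears C(=CH2)CO2Me) | O[C@@H]1[C@@H](O[Si](C)(C)C(C)(C)C)[C@@H](C)C2=CC(=O)[C@](C)(O2)[C@H](O[Si](C)(C)C(C)(C)C)[C@@H](OCOC)[C@H]1C(=C)C(=O)OC | intermediate
32 | 5,9-bis(TBS) ether, 8-MOM ether of the 8-deacyl target | C=C1C(=O)O[C@@H]2[C@@H](O[Si](C)(C)C(C)(C)C)[C@@H](C)C3=CC(=O)[C@](C)(O3)[C@H](O[Si](C)(C)C(C)(C)C)[C@@H](OCOC)[C@@H]12 | intermediate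
33 | 5,9-bis(TBS) ether of the 8-deacyl target (C8–OH free) | C=C1C(=O)O[C@@H]2[C@@H](O[Si](C)(C)C(C)(C)C)[C@@H](C)C3=CC(=O)[C@](C)(O3)[C@H](O[Si](C)(C)C(C)(C)C)[C@@H](O)[C@@H]12 | intermediate
34 | 3-methylbutanoic (isovaleric) anhydride | CC(C)CC(=O)OC(=O)CC(C)C | starting material
35 | 5,9-bis(TBS) ether of the target | C=C1C(=O)O[C@@H]2[C@@H](O[Si](C)(C)C(C)(C)C)[C@@H](C)C3=CC(=O)[C@](C)(O3)[C@H](O[Si](C)(C)C(C)(C)C)[C@@H](OC(=O)CC(C)C)[C@@H]12 | intermediate
36 | (4R,5S,6S,7S,8S,9R,10R)-5,9-dihydroxy-8-(3-methylbutanoyloxy)-1-oxo-3,10-epoxygermacra-2,11(13)-dien-12,6-olide | C=C1C(=O)O[C@@H]2[C@@H](O)[C@@H](C)C3=CC(=O)[C@](C)(O3)[C@H](O)[C@@H](OC(=O)CC(C)C)[C@@H]12 | target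

Total step count: 20. Longest linear sequence: 20 steps (1 to 36); the lactic acid, carbamoyl chloride, allyl ether, acrylate and anhydride inputs need no separate steps.

Steps most likely to fail

Step 7 (Proposed new method). The bridged closure may be too slow because of the strain of the bicyclo[2.2.1] skeleton, so that the enolate decays. Deprotonation at the amide methylene followed by β-elimination of the carboxylate would open the acetal and erase the stereochemical relay. The fallback uses known chemistry, sets out from 6 and comes back at 19. Alkyne 6 is lithiated and carboxylated with methyl chloroformate to methyl (4S,5S)-5,6-bis(tert-butyldimethylsilyloxy)-4-methylhex-2-ynoate F1. Alkoxide-catalysed oxa-Michael addition of racemic 2-hydroxy-N-methoxy-N-methylpropanamide gives the β-alkoxyacrylate F2. LiN(SiMe3)2 then closes the same C1–C10 bond by a Dieckmann-type acylation, the known furanone annulation of α-hydroxy carbonyl compounds with alkynoates, and gives the furanone Weinreb amide F3. C10 is not controlled here, so F3 forms as both epimers, which are separated. DIBAL-H reduction of the (10S) epimer at −78 °C gives 19.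

Step 17. Ring closure may show poor facial selectivity at C6 and C7 (cis-fused lactone or the C6 epimer), or intermolecular coupling may compete. The fallback sets out from 26 and comes back at 32. Adduct 26 is acetylated (Ac2O, DMAP) to the allylic acetate F4. The primary silyl ether is removed (CSA, MeOH) to the C6 alcohol F5, which is oxidised with Dess–Martin periodinane to the C6 aldehyde F6. Pd(PPh3)4 with InI turns the acetate into an allylindium by umpolung of the π-allylpalladium intermediate. This closes the ring through a different, indium-centred transition state to hydroxy ester 31 and lactone 32.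

Step 6. The oxocarbenium ion may lose a C2 proton to give the enol ether instead of closing the acetal ring, the new acetal centre may form with low selectivity, or C4 may epimerise through enolisation of the ketone. The fallback sets out from 9 and comes back at 13. (R)-Lactic acid 11 is added twice across the ynamide under amine catalysis: conjugate addition of the carboxylate, then 5-exo addition of the hydroxyl group to the enol ester. This gives 13 without passing through the ketone and makes no new compound (F0).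

Further compounds
F1 | step 7 | methyl (4S,5S)-5,6-bis(tert-butyldimethylsilyloxy)-4-methylhex-2-ynoate | CC(C)(C)[Si](C)(C)OC[C@@H](O[Si](C)(C)C(C)(C)C)[C@@H](C)C#CC(=O)OC
F2 | step 7 | methyl (4R,5S)-5,6-bis(tert-butyldimethylsilyloxy)-3-{[1-(N-methoxy-N-methylamino)-1-oxopropan-2-yl]oxy}-4-methylhex-2-enoate (alkene geometry and lactamide centre undefined) | CC(C)(C)[Si](C)(C)OC[C@@H](O[Si](C)(C)C(C)(C)C)[C@@H](C)C(=CC(=O)OC)OC(C)C(=O)N(C)OC
F3 | step 7 | (2S)-5-[(2R,3S)-3,4-bis(tert-butyldimethylsilyloxy)butan-2-yl]-N-methoxy-N,2-dimethyl-3-oxo-2,3-dihydrofuran-2-carboxamide | CC(C)(C)[Si](C)(C)OC[C@@H](O[Si](C)(C)C(C)(C)C)[C@@H](C)C1=CC(=O)[C@](C)(O1)C(=O)N(C)OC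
F4 | step 17 | C7 acetate of 26 | CC(C)(C)[Si](C)(C)OC[C@@H](O[Si](C)(C)C(C)(C)C)[C@@H](C)C1=CC(=O)[C@](C)(O1)[C@H](O[Si](C)(C)C(C)(C)C)[C@@H](OCOC)C(OC(C)=O)C(=C)C(=O)OC
F5 | step 17 | C6 primary alcohol of F4 | OC[C@@H](O[Si](C)(C)C(C)(C)C)[C@@H](C)C1=CC(=O)[C@](C)(O1)[C@H](O[Si](C)(C)C(C)(C)C)[C@@H](OCOC)C(OC(C)=O)C(=C)C(=O)OC
F6 | step 17 | C6 aldehyde of F4 | O=C[C@@H](O[Si](C)(C)C(C)(C)C)[C@@H](C)C1=CC(=O)[C@](C)(O1)[C@H](O[Si](C)(C)C(C)(C)C)[C@@H](OCOC)C(OC(C)=O)C(=C)C(=O)OC
F0 | step 6 | none | none
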